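The constants used here were drawn at random within sensible limits; the result is computed.

0.457 M of free substrate is the crossover concentration: at this [substrate], at 80 °C, closure to single ring and dimerisation, counted with two substrate per turn, use substrate equally fast.

| flask | substrate | temperature | time |
|---|---|---|---|
| Thursday's | 1.6 M | 80 °C | 15 min |
| Sunday's | 1.6 M | 100 °C | 15 min |
| Monday's | 1.6 M | 120 °C | 15 min |

* which of the two there is more of at the end, counted by the substrate in each, Thursday's (ring dimer / single ring)
* which of the two there is more of at the end, counted by the substrate in each, Sunday's (ring dimer / single ring)
* which of the two there is more of at the end, counted by the substrate in each, Monday's (ring dimer / single ring)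
* single ring at the end, in percent of the substrate charged, Thursday's
* single ring at the end, in percent of the substrate charged, Sunday's
* single ring at the end, in percent of the substrate charged, Monday's

- percent here means substrate units held: one open dimer or ring dimer or idle adduct or side product counts as two
- percent here means substrate units held: one open trimer counts as three
- what is said of single ring includes idle adduct
- two of one species on the left: rate k times its square, two consumed each time
- all constants are for 80 °C and move with temperature by the activation energies and enthalpies
- in an amount of single ring, one idle adduct counts as one single ring

    substrate + single ring ⇌ idle adduct, settled at all times (K1 = 19 M⁻¹, ΔH1 = −32.0 kJ mol⁻¹)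
    open dimer → ring dimer (k2 = 0.0072 s⁻¹, Ea2 = 106 kJ mol⁻¹)
    2 substrate → open dimer (k3 = 0.069 M⁻¹ s⁻¹, Ea3 = 63.0 kJ mol⁻¹)
    substrate → single ring (k4 = 0.063 s⁻¹, Ea4 = 82.0 kJ mol⁻¹)
    substrate + single ring → side product (k5 = 0.012 M⁻¹ s⁻¹, Ea5 = 69.0 kJ mol⁻¹)
    substrate + open dimer → open trimer (k6 = 0.069 M⁻¹ s⁻¹, Ea6 = 69.0 kJ mol⁻¹)
    (constants at 80 °C)

Closure goes with [substrate] and dimerisation with its square, so their ratio, a selectivity factor, is crossover/[substrate]. On Thursday's flask this ratio is 0.285 at the charge, so dimerisation leads at first, yet closure leads once [substrate] has fallen below the crossover. Neither end describes the whole run, so the two are joined. Between these two steps, the share of substrate closing at each moment is crossover/(crossover + [substrate]), and adding these shares from the charge down to nothing gives, with x = charge/crossover, a single-ring yield of ln(1 + x)/x.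

Does 15 min allow the run to finish? By closure, free substrate has a half-life of 11.0 s at 80 °C, much shorter than the time, so this reckoning takes the yield from branching.

What does temperature do? Closure has the higher activation energy, so the crossover rises to 0.646 M on Sunday's flask and 0.882 M on Monday's. The reckoned yields are 42.9% on Thursday's, 50.3% on Sunday's and 57.0% on Monday's. Open trimer, side product and idle adduct are left out of this reckoning, though the equilibrium constant times charged [substrate] is 30 on Thursday's, so these figures are rough.

Which product leads? On Sunday's and Monday's flasks, the reckoned single ring exceeds the remainder. On Thursday's, ring dimer would need more than 75.1% of the remaining 57.1%. But on Thursday's, at charged [substrate], open dimer takes up substrate 15.3 times as fast as it closes, so open trimer claims part of that remainder. Single ring is therefore reckoned ahead in each flask.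

The forecast also puts single ring ahead, with 45%, 51% and 56%. It lies above this reckoning on Thursday's and below it on Monday's. In its words, “its share grows with temperature because ring closure has a higher activation energy than dimerisation”.

The simulation gives 45.0%, 52.3% and 58.6% of single ring, against 27.1%, 25.3% and 23.4% of ring dimer, so single ring leads in each flask and the forecast's answers hold.

In Monday's flask at 0.0111 min, closure uses substrate 3.1 times as fast as dimerisation, which with the crossover of 0.882 M puts free [substrate] near 0.285 M, below the crossover; half of the dimerisation up to the end is done by 0.131 s. A neighbour of Monday's charged with 0.64 M has x = 0.726 in place of 1.81, the same formula gives 75.2%, and that flask holds 76.3% of single ring.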